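Retrosynthesis: each butenolide is cut at its lactone carbonyl (C7 and C23, both from CO) and at C10–C5 and C16–C17 (two pentanoyl groups); the tricyclic core is then cut at C25–C29 and at C13–C14, back to 1,3-dimethoxybenzene 1 and 3-ethoxycyclohex-2-en-1-one 2.
Forward: the aryl–ring A bond C13–C14 is made first, C13 is set, the phenols are freed, and one bond (C25–C29) closes the bicyclo[2.2.2]octane; carbonyl differentiation, double C-acylation, double triflation and double carbonylative lactonisation then complete chains and lactones.
Enabling feature: with C15 and C27 as ketones, ring C14–C15–C16–C25–C26–C27 is the diketo tautomer of a resorcinol that carries C13 on C14; its C25, para to C14, is bonded to C29, the α-carbon of the C9 ketone of ring A (C9–C13, C29).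
Stereochemistry: C13 comes from a ligand-controlled CuH conjugate reduction; C14, C25 and C29 are relayed from C13 in the bridging closure; C27 comes from a thermodynamically controlled dissolving-metal reduction.
Both Z enol-lactone alkenes arise from O-capture of the less hindered ketone enolates.
Key step: step 4

Remark: atom labels C1 to C29 follow the order of the atoms in the target SMILES; plain numerals are compound numbers.
Assumption: the (S)-ligand of step 2 is taken to give the (S)-ketone, by analogy with other 3-substituted cyclohexenones; if a trial reduction shows the opposite sense, the (R)-ligand is used and nothing else changes.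
Assumption: ketophenol 8 is treated throughout as its open keto form; ring-chain tautomerism between one phenol oxygen and the C9 carbonyl is reversible under acid and is taken not to affect steps 3 and 4.

Step 1
Reactants: 1 1,3-dimethoxybenzene; 2 3-ethoxycyclohex-2-en-1-one
Product: 5 3-(2,6-dimethoxyphenyl)cyclohex-2-en-1-one, via 2,6-dimethoxyphenyllithium 3 (not isolated), via lithium carbinolate 4 (not isolated)
Conditions: n-BuLi, THF, 0 °C to rt; 2, −78 to 0 °C; 2 M HCl, rt
Reagents that add atoms: none
Why: Lithiation between the two methoxy groups (directed ortho-metalation), 1,2-addition of aryllithium 3 to the vinylogous ester and acid hydrolysis with loss of ethanol and allylic transposition (Stork–Danheiser sequence) should give the 3-arylenone, in which no stereocentre is present yet.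

Step 2
Reactants: 5 3-(2,6-dimethoxyphenyl)cyclohex-2-en-1-one
Product: 6 (S)-3-(2,6-dimethoxyphenyl)cyclohexan-1-one
Conditions: Cu(OAc)2·H2O (3 mol %), (S)-DTBM-SEGPHOS (3.3 mol %), (MeO)2MeSiH (2 equiv), t-BuOH (2 equiv), toluene, 0 °C to rt
Reagents that add atoms: none
Why: A SEGPHOS-ligated CuH adds hydride to C13 of the β-aryl enone from one face and the copper enolate is protonated by t-BuOH (catalytic asymmetric conjugate reduction, which tolerates hindered β-substituents), so that C13 is set by the ligand.

Step 3
Reactants: 6 (S)-3-(2,6-dimethoxyphenyl)cyclohexan-1-one
Product: 8 (S)-3-(2,6-dihydroxyphenyl)cyclohexan-1-one, via aryl bis(dibromoborinate) 7 (not isolated)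
Conditions: BBr3 (3 equiv), CH2Cl2, −78 to 0 °C; H2O
Reagents that add atoms: none
Why: BBr3 cleaves both aryl methyl ethers through borinate 7 (Lewis acid ether cleavage) without touching the ketone or C13.

Step 4
Reactants: 8 (S)-3-(2,6-dihydroxyphenyl)cyclohexan-1-one
Product: 10 tricyclic triketone (ketones at C9 C15 C27; bicyclo[2.2.2]octane-2,6-dione cis-fused at C13–C29 to ring A), via ring-closed bis-enol 9 (not isolated)
Conditions: AlBr3 (5 equiv), CH2Br2 (0.02 M), 0 °C to rt; poured into ice-cold 1 M HCl, used at once
Reagents that add atoms: none
Why: Proposed new method: AlBr3 converts the phenols into aryloxyaluminium dibromides and sets HBr free, and the resulting HBr–AlBr3 acid protonates the ring reversibly; the minor cation protonated at C14 has that carbon sp3 and cationic character at C25, and in it the enol carbon C29 of the C9 ketone (as enol or aluminium enolate) can reach across the ring, so that C29–C25 bond formation and C-protonation of bis-enol 9 at C16 and C26 give the dione, which is held as its carbonyl–AlBr3 complexes until the cold quench. The closest known reactions are the aluminium halide- or superacid-promoted additions of arenes and of hydride donors to the C-protonated (keto) forms of naphthols and resorcinols, and acid-catalysed intramolecular Michael additions of ketones to enones. The one new bond closes the bicyclo[2.2.2]octane by a 6-(enolexo)-endo-trig attack on the central carbon of the 1,5-dioxygenated pentadienyl cation, the ring being forced into a boat. C14, C25 and C29 are all relayed from C13: the two-atom link C13–C29 can span the ring only as a cis bridge, which fixes the cis C13/C29 fusion and both bridgeheads, and the two oxygenated ring carbons are equivalent until the bond forms. The step needs conjugate bonding of C29 to C25 rather than aldol-type bonding of the other enol carbon, C10, to C15 or C27, which is also a six-membered closure; the substrate favours the former because the oxygen-bearing termini of the cation hold their charge on oxygen and leave the largest coefficient on C25, as in the conjugate mode seen with the naphthol keto forms, and because the aldol adduct is a tertiary aluminium alkoxide that can revert. It also needs the equilibrium to rest with the dione, for which complexation of three carbonyl groups by the stoichiometric Lewis acid and a quench that does not equilibrate are the only levers.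

Step 5
Reactants: 10 tricyclic triketone
Product: 11 C9,C15-bis(ethylene ketal) of 10 with the C27 ketone free
Conditions: Me3SiOCH2CH2OSiMe3 (2.2 equiv), Me3SiOTf (5 mol %), CH2Cl2, −78 to −30 °C; pyridine
Reagents that add atoms: 1,2-bis(trimethylsilyloxy)ethane, C[Si](C)(C)OCCO[Si](C)(C)C
Why: Silyl-transfer ketalisation (Me3SiOTf-catalysed, aprotic, low temperature) should mask the unhindered carbonyls C9 and C15, whereas a dioxolane at C27 would press one of its oxygens against C12H2 of ring A; masking C9 also removes the carbonyl that any retro-Michael cleavage of the new bond would need, and no stereocentre is formed.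

Step 6
Reactants: 11 bis(ethylene ketal) ketone
Product: 12 C27 alcohol of 11 (hydroxyl in the cleft facing the C15–C16 bridge)
Conditions: Li, NH3(l), THF, t-BuOH, −78 °C; NH4Cl
Reagents that add atoms: none
Why: Dissolving-metal reduction of the ketone gives the thermodynamically preferred carbinol, and at C27 that is the epimer with hydroxyl in the open cleft toward the C15–C16 bridge (hydrogen-bonded to a dioxolane oxygen) and hydrogen toward C12H2, which is the configuration of the target.

Step 7
Reactants: 12 C27 alcohol
Product: 13 tert-butyldimethylsilyl ether of 12
Conditions: t-BuMe2SiOTf, 2,6-lutidine, CH2Cl2, −78 to 0 °C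
Reagents that add atoms: tert-butyldimethylsilyl trifluoromethanesulfonate, CC(C)(C)[Si](C)(C)OS(=O)(=O)C(F)(F)F
Why: Silylation of the hindered secondary alcohol with the silyl triflate and a hindered pyridine base is standard and leaves the dioxolanes intact, giving a protecting group that will survive enolate, triflation and carbonylation conditions and can be removed without a nucleophile.

Step 8
Reactants: 13 silyl ether bis-ketal
Product: 14 C9,C15-diketone carrying the C27 silyl ether
Conditions: PPTS, acetone–H2O (10:1), 55 °C
Reagents that add atoms: water, O
Why: Mildly acidic ketal hydrolysis frees both ketones while a secondary tert-butyldimethylsilyl ether survives pyridinium p-toluenesulfonate.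

Step 9
Reactants: 14 C9,C15-diketone; 15 pentanoyl chloride
Product: 17 C10,C16-bis(pentanoyl) derivative of 14 (two enolised 2-acyl ketones), via dilithium bis-enolate 16 (not isolated)
Conditions: LiN(SiMe3)2 (4.4 equiv), THF–toluene, −78 °C; 15 (2.2 equiv), −78 to 0 °C; aq. NH4Cl
Reagents that add atoms: none
Why: Kinetic lithium enolates form toward C16 (the C15 ketone has no other choice, C14 being a bridgehead) and toward C10 (CH2 rather than the tertiary, hindered C29), and their crossed Claisen-type C-acylation with the acid chloride gives the two enolised 2-acyl ketones, the extra base taking up their acidity; no stereocentre needs control because C10 and C16 are enolised.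

Step 10
Reactants: 17 bis(2-acyl ketone)
Product: 18 bis(enol triflate) (triflyloxy on C9 and C15; pentanoyl on C10 and C16)
Conditions: Tf2O (2.4 equiv), i-Pr2NEt (3 equiv), CH2Cl2, −78 °C
Reagents that add atoms: trifluoromethanesulfonic anhydride, O=S(=O)(OS(=O)(=O)C(F)(F)F)C(F)(F)F
Why: O-Sulfonylation of the chelated ring enols of the two 2-acyl ketones gives the β-triflyloxy enones with the triflate on the ring carbon, as in the standard preparation of 2-acylcycloalk-1-enyl triflates (enol triflate formation from β-diketones).

Step 11
Reactants: 18 bis(enol triflate)
Product: 19 O-tert-butyldimethylsilyl ether of the target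
Conditions: Pd(PPh3)4 (10 mol %), CO (3 atm), i-Pr2NEt (3 equiv), MeCN, 60 °C
Reagents that add atoms: carbon monoxide, [C-]#[O+]
Why: Zerovalent palladium inserts into each vinyl triflate, CO insertion gives an acylpalladium at C9 and at C15, and the oxygen of the neighbouring ketone enolate captures it to close the five-membered enol lactone (carbonylative enol-lactonisation, known for (Z)-β-halo enones and o-halophenyl ketones), the Z alkene arising because the propyl-bearing enolate carbon turns its substituent away from the ring.

Step 12
Reactants: 19 silyl ether of the target
Product: 20 target CNP0289078.1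
Conditions: HF·pyridine, THF–pyridine, 0 °C to rt
Reagents that add atoms: none
Why: Fluoride-mediated desilylation under weakly acidic, non-nucleophilic conditions should free the C27 hydroxyl without opening the two enol lactones or isomerising the Z alkenes.

Compound list
1 | 1,3-dimethoxybenzene | COc1cccc(OC)c1 | starting material
2 | 3-ethoxycyclohex-2-en-1-one | CCOC1=CC(=O)CCC1 | starting material
3 | 2,6-dimethoxyphenyllithium | [Li]c1c(OC)cccc1OC | intermediate
4 | lithium 1-(2,6-dimethoxyphenyl)-3-ethoxycyclohex-2-en-1-olate (racemic carbinolate) | CCOC1=CC([O-])(c2c(OC)cccc2OC)CCC1.[Li+] | intermediate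
5 | 3-(2,6-dimethoxyphenyl)cyclohex-2-en-1-one | COc1cccc(OC)c1C1=CC(=O)CCC1 | intermediate
6 | (S)-3-(2,6-dimethoxyphenyl)cyclohexan-1-one | O=C2CCC[C@H](c1c(OC)cccc1OC)C2 | intermediate
7 | (S)-3-[2,6-bis(dibromoboryloxy)phenyl]cyclohexan-1-one | O=C2CCC[C@H](c1c(OB(Br)Br)cccc1OB(Br)Br)C2 | intermediate
8 | (S)-3-(2,6-dihydroxyphenyl)cyclohexan-1-one | O=C2CCC[C@H](c1c(O)cccc1O)C2 | intermediate
9 | ring-closed bis-enol (C25–C29 bond formed; enols C15=C16 and C27=C26; C9 ketone) | O=C2CCC[C@@H]1[C@H]3C(O)=C[C@H](C=C3O)[C@H]21 | intermediate
10 | tricyclic triketone: bicyclo[2.2.2]octane-2,6-dione (bridgeheads C14 and C25, ketones C15 and C27) cis-fused at C13–C29 to cyclohexanone ring A (ketone C9), ring A lying over the C27–C26 bridge | O=C2CCC[C@@H]1[C@H]3C(=O)C[C@H](CC3=O)[C@H]21 | intermediate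
11 | bis(ethylene ketal) of 10 at C9 and C15, C27 ketone free | O1CCOC12CCC[C@@H]3[C@H]4C5(OCCO5)C[C@H](CC4=O)[C@H]23 | intermediate
12 | C27 alcohol of 11, hydroxyl facing the C15–C16 bridge and anti to ring A | O1CCOC12CCC[C@@H]3[C@H]4C5(OCCO5)C[C@H](C[C@@H]4O)[C@H]23 | intermediate
13 | tert-butyldimethylsilyl ether of 12 | O1CCOC12CCC[C@@H]3[C@H]4C5(OCCO5)C[C@H](C[C@@H]4O[Si](C)(C)C(C)(C)C)[C@H]23 | intermediate
14 | tricyclic C9,C15-diketone with C27 silyl ether | O=C2CCC[C@@H]1[C@H]3C(=O)C[C@H](C[C@@H]3O[Si](C)(C)C(C)(C)C)[C@H]21 | intermediate
15 | pentanoyl chloride | CCCCC(Cl)=O | starting material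
16 | dilithium bis-enolate of 14 (enolates C9=C10 and C15=C16) | [Li+].[Li+].[O-]C2=CCC[C@@H]1[C@H]3C([O-])=C[C@H](C[C@@H]3O[Si](C)(C)C(C)(C)C)[C@H]21 | intermediate
17 | C10,C16-bis(pentanoyl) derivative of 14, drawn as the two ring enols | OC2=C(C(=O)CCCC)CC[C@@H]1[C@H]3C(O)=C(C(=O)CCCC)[C@H](C[C@@H]3O[Si](C)(C)C(C)(C)C)[C@H]21 | intermediate
18 | bis(enol triflate) of 17: triflyloxy on C9 and C15, pentanoyl on C10 and C16 | FC(F)(F)S(=O)(=O)OC2=C(C(=O)CCCC)CC[C@@H]1[C@H]3C(OS(=O)(=O)C(F)(F)F)=C(C(=O)CCCC)[C@H](C[C@@H]3O[Si](C)(C)C(C)(C)C)[C@H]21 | intermediate
19 | O-tert-butyldimethylsilyl ether of the target (both (Z)-butylidene butenolides in place) | CCC/C=C1\OC(=O)C2=C1CC[C@@H]1[C@H]3C4=C(/C(=C/CCC)OC4=O)[C@H](C[C@@H]3O[Si](C)(C)C(C)(C)C)[C@H]21 | intermediate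
20 | CNP0289078.1 | CCC/C=C1\OC(=O)C2=C1CC[C@@H]1[C@H]3C4=C(/C(=C/CCC)OC4=O)[C@H](C[C@@H]3O)[C@H]21 | target

Total step count: 12. Longest linear sequence: 12 steps, from 1,3-dimethoxybenzene 1.

Steps most likely to fail

Step 4. The closure is reversible and costs the aromaticity of the ring, so the equilibrium may rest with the arene (retro-Michael cleavage of C25–C29 with rearomatisation). The C10 enol may instead bond to C15 or C27 in an aldol mode, and loss of water from that adduct would restore an arene irreversibly. Reversible loss and re-addition of the cyclohexanone unit at the ipso-protonated ring could also erode the configuration at C13 or move the side chain to C16, and phenol–ketone condensation between molecules competes at higher concentration. The fallback keeps the same bond formation but blocks the return to an arene, using known reactions, and sets out from 8. PhI(OAc)2 (2.2 equiv) in MeOH at 0 °C (oxidative methoxylation of a phenol to a quinone monoketal, here through the 4-methoxyresorcinol) should give (S)-3-hydroxy-4,4-dimethoxy-2-(3-oxocyclohexyl)cyclohexa-2,5-dien-1-one F1, whose ketal carbon C16 carries no hydrogen. Camphorsulfonic acid (cat.) in CH2Cl2 should then effect an ordinary intramolecular ketone-to-enone Michael addition of C29 to C25 through the C14–H diketo tautomer, the ring-closing half of a double Michael route to bicyclo[2.2.2]octanones, to give the 16,16-dimethoxy triketone F2. Either bridge position of the ketal is acceptable, since both converge in the next operation. SmI2 in THF–MeOH at −78 °C (reductive cleavage of α-alkoxy ketones) removes both methoxy groups and comes back to the route at 10.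

Step 5. The two bridge carbonyls may not be told apart well enough (ketalisation at C27 in place of C15), or the labile triketone may fragment by retro-Michael cleavage before C9 is masked. The fallback replaces steric discrimination by a reagent-controlled reduction and sets out from 10. A ketoreductase chosen from a commercial panel (NADP+, i-PrOH, pH 7 buffer, 30 °C) for reduction of the C27 carbonyl alone from its hindered face should give the hydroxy diketone F3; enzymatic mono-reduction of bicyclo[2.2.2]octane-2,6-diones to single ketols is established. Silylation with t-BuMe2SiCl and imidazole in DMF comes back to the route at 14, so steps 5 to 8 are bypassed.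

Step 11. The acylpalladium may be captured by the enolate carbon rather than its oxygen (cyclopentenedione formation), the enolate may close with mixed alkene geometry, or the amine may add to the β-triflyloxy enone before oxidative addition. The fallback separates carbonylation from lactonisation and sets out from 18. Hydroxycarbonylation with Pd(OAc)2/1,3-bis(diphenylphosphino)propane, CO and water in DMF with i-Pr2NEt should give the two (Z)-γ-keto acids, which rest as the bis(γ-hydroxybutenolide) F4. Acid-catalysed dehydration (p-toluenesulfonic acid, cat., toluene, 4 Å sieves, 60 °C), the classical route to (Z)-alkylidene butenolides and phthalides under thermodynamic control, comes back to the route at 19.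

Further compounds
F1 | step 4 | (S)-3-hydroxy-4,4-dimethoxy-2-(3-oxocyclohexyl)cyclohexa-2,5-dien-1-one | O=C1C=CC(OC)(OC)C(O)=C1[C@H]1CCCC(=O)C1
F2 | step 4 | 16,16-dimethoxy derivative of triketone 10 (dimethyl ketal carbon C16 next to the C15 ketone, on the bridge remote from ring A) | O=C2CCC[C@@H]1[C@H]3C(=O)C(OC)(OC)[C@H](CC3=O)[C@H]21
F3 | step 5 | hydroxy diketone: 10 with the C27 carbonyl reduced to the carbinol of target configuration | O=C2CCC[C@@H]1[C@H]3C(=O)C[C@H](C[C@@H]3O)[C@H]21
F4 | step 11 | bis(γ-hydroxybutenolide): 19 with water added across each exocyclic alkene, hydroxyl on C5 and on C17 (mixture of hemiketal epimers) | CCCCC1(O)OC(=O)C2=C1CC[C@@H]1[C@H]3C4=C(C(O)(CCCC)OC4=O)[C@H](C[C@@H]3O[Si](C)(C)C(C)(C)C)[C@H]21
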